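**Plan**
- Retrosynthesis: the late groups are stripped first (C3 enal back to a C5 vinyl group, oxirane back to a glycerate-derived dioxolane, angelate, C13 methylene). The carbocycle is then cut at C5–C6 and C9–C10 in one stroke, and both fragments go back to one chiral-pool ester.
- Enabling feature: the cyclohexane is a 1,4-diol (O6, O9) whose carbinol carbons C6 and C9 flank the vicinal pair C5–C10, each bearing a two-carbon branch (C4=C15 on C5; C1–C2 on quaternary C10). These are two homoallylic-alcohol retrons sharing the C5–C10 bond, which translates into an allylic 1,2-bis(boronate) plus a 1,4-dialdehyde.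
- Forward: ester 1 → (E)-diene → enantioselective 1,2-diboration (fragment A); ester 1 → (Z)-enoate → anti vinyl-cuprate addition → trans-lactone dialdehyde (fragment B, lactone ring made first).
- A double allylboration joins A and B at the quaternary C10 and closes the cyclohexane onto the lactone. Then: C6 inversion, C13 methylenation, angeloylation, oxirane closure, vinyl → CH2CHO → α-methylene aldehyde.
- Stereochemistry: C1 and C8 from the chiral pool; C7 by 1,2-induction; C10 and C9 by chirality transfer from the catalyst-set C–B centre; C5 by the chair ring closure; C6 by hindered-hydride reduction; alkene geometries from olefination (E) and angelic acid (Z).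

Key step: step 10

Remark (numbering used below): elemane locants. C5–C10 are the cyclohexane carbons (C10 quaternary, C14 its methyl); C11/C12/O8 form the lactone on C7–C8; C13 is its methylene; C4 (with C3, C15) is the unit on C5; C1–C2 is the unit on C10. β is the ring face that carries C14.

**Step 1**
Reactants: 1 methyl (4S)-2,2-dimethyl-1,3-dioxolane-4-carboxylate
Product: 3 1-[(4S)-2,2-dimethyl-1,3-dioxolan-4-yl]ethan-1-one, via Weinreb amide 2 (not isolated)
Conditions: MeNH(OMe)·HCl, iPrMgCl, THF, −20 °C; then MeMgBr, −20 → 0 °C; aq. NH4Cl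
Reagents that add atoms: methylmagnesium bromide, C[Mg]Br
Why: The ester is converted in the flask to the Weinreb amide, whose chelated tetrahedral adduct with MeMgBr should stop at the ketone, and the low temperature preserves the α-alkoxy stereocentre.

**Step 2**
Reactants: 3 1-[(4S)-2,2-dimethyl-1,3-dioxolan-4-yl]ethan-1-one
Product: 4 (2E)-3-[(4R)-2,2-dimethyl-1,3-dioxolan-4-yl]-N-methoxy-N-methylbut-2-enamide
Conditions: (EtO)2P(O)CH2C(O)N(OMe)Me, NaH, THF, 0 °C → rt
Reagents that add atoms: diethyl [2-(methoxy(methyl)amino)-2-oxoethyl]phosphonate, CCOP(=O)(CC(=O)N(C)OC)OCC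
Why: Horner–Wadsworth–Emmons olefination of the methyl ketone should place the amide carbonyl trans to the larger dioxolanyl group (E), the geometry that later decides the C10 configuration; the minor Z isomer is removed by chromatography.

**Step 3**
Reactants: 4 (2E)-3-[(4R)-2,2-dimethyl-1,3-dioxolan-4-yl]-N-methoxy-N-methylbut-2-enamide
Product: 5 (2E)-3-[(4R)-2,2-dimethyl-1,3-dioxolan-4-yl]but-2-enal
Conditions: iBu2AlH, THF, −78 °C; aq. potassium sodium tartrate
Reagents that add atoms: none
Why: iBu2AlH reduces the Weinreb amide to a stable chelated hemiaminal that releases the enal only on work-up, so neither over-reduction nor 1,4-reduction is expected.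

**Step 4**
Reactants: 5 (2E)-3-[(4R)-2,2-dimethyl-1,3-dioxolan-4-yl]but-2-enal
Product: 6 (4R)-2,2-dimethyl-4-[(2E)-penta-2,4-dien-2-yl]-1,3-dioxolane
Conditions: Ph3PCH3Br, KOtBu, THF, 0 °C
Reagents that add atoms: methyltriphenylphosphonium bromide, C[P+](c1ccccc1)(c1ccccc1)c1ccccc1.[Br-]
Why: Wittig methylenation of the enal should give the terminal diene without touching the trisubstituted alkene geometry or the acetonide.

**Step 5**
Reactants: 6 (4R)-2,2-dimethyl-4-[(2E)-penta-2,4-dien-2-yl]-1,3-dioxolane
Product: 7 allylic 1,2-bis(pinacolboronate) with a 2R C–B centre and the (E)-alkene retained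
Conditions: B2pin2, Pt2(dba)3 (cat.), TADDOL-derived phenylphosphonite ligand (the enantiomer that gives the 2R boronate), toluene, 60 °C
Reagents that add atoms: bis(pinacolato)diboron, CC1(C)OB(OC1(C)C)B1OC(C)(C)C(C)(C)O1
Why: Zerovalent-platinum-catalysed enantioselective 1,2-diboration: the cis methyl at the 4,4-disubstituted terminus blocks the s-cis conformer needed for 1,4-addition, so B–B adds across the terminal vinyl group and the chiral phosphonite sets the secondary C–B stereocentre (catalyst control, the remote dioxolane being a spectator).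

**Step 6**
Reactants: 1 methyl (4S)-2,2-dimethyl-1,3-dioxolane-4-carboxylate
Product: 9 methyl (2Z)-3-[(4R)-2,2-dimethyl-1,3-dioxolan-4-yl]prop-2-enoate, via aldehyde 8 (not isolated)
Conditions: iBu2AlH, CH2Cl2, −78 °C; then MeOH, Ph3P=CHCO2Me, −78 °C → rt
Reagents that add atoms: methyl (triphenylphosphoranylidene)acetate, COC(=O)C=P(c1ccccc1)(c1ccccc1)c1ccccc1
Why: Half-reduction of the ester and Wittig olefination of the released aldehyde in methanol, which is Z-selective for α-alkoxy aldehydes, avoids isolating the labile glyceraldehyde acetonide and leaves its stereocentre (later C8) untouched.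

**Step 7**
Reactants: 9 methyl (2Z)-3-[(4R)-2,2-dimethyl-1,3-dioxolan-4-yl]prop-2-enoate
Product: 11 (4S,5R)-4-ethenyl-5-(hydroxymethyl)oxolan-2-one, via ester 10 (not isolated)
Conditions: CH2=CHMgBr, CuI, THF, −78 → −40 °C; aq. NH4Cl; then crude adduct, 2 M HCl, THF, rt
Reagents that add atoms: vinylmagnesium bromide, C=C[Mg]Br
Why: Vinyl cuprate 1,4-addition to the (Z)-γ-alkoxy enoate should occur anti to the γ-C–O bond in the conformer fixed by allylic 1,3-strain (1,2-induction sets C7), and acid then removes the acetonide and closes the γ-lactone, which is therefore trans-4,5-disubstituted.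

**Step 8**
Reactants: 11 (4S,5R)-4-ethenyl-5-(hydroxymethyl)oxolan-2-one
Product: 12 (2R,3S)-3-ethenyl-5-oxooxolane-2-carbaldehyde
Conditions: Dess–Martin periodinane, CH2Cl2, 0 °C → rt
Reagents that add atoms: none
Why: Dess–Martin oxidation of the primary alcohol under non-basic conditions should give the α-acyloxy aldehyde without epimerisation at C8.

**Step 9**
Reactants: 12 (2R,3S)-3-ethenyl-5-oxooxolane-2-carbaldehyde
Product: 14 (2R,3R)-5-oxooxolane-2,3-dicarbaldehyde, via ozonide 13 (not isolated)
Conditions: O3, CH2Cl2, −78 °C; then PPh3, −78 °C → rt; used crude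
Reagents that add atoms: ozone, [O-][O+]=O
Why: Ozonolysis of the vinyl group with reductive PPh3 work-up unmasks the second aldehyde under neutral conditions, and the dialdehyde is used at once to avoid β-elimination or epimerisation.

**Step 10**
Reactants: 7 allylic 1,2-bis(pinacolboronate); 14 (2R,3R)-5-oxooxolane-2,3-dicarbaldehyde
Product: 17 6α,9α-diol lactone (C6 epimer of the target core), via allylboronate 15 (not isolated), via bis(borate) 16 (not isolated)
Conditions: toluene, 4 Å molecular sieves, 60 °C; then H2O, THF, rt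
Reagents that add atoms: none
Why: Two consecutive allylborations run through closed six-membered (Zimmerman–Traxler) chairs: the secondary allylic C–B bond of 7 adds through its disubstituted terminus C10 to the more electrophilic α-acyloxy aldehyde C9 (C9–C10, quaternary centre), which transposes the alkene and turns the primary C15–B bond into a new (E)-allylboronate 15 that adds intramolecularly through C5 to the C6 aldehyde (C5–C6). The closest known reaction type is the tandem diene 1,2-diboration/double allylboration of 1,4-dicarbonyl compounds to cyclohexane-1,4-diols. The cyclohexane closes by 6-exo-trig attack of C5 on the C6 carbonyl through a trans-decalin-like bicyclic transition state in which the preformed trans-lactone holds C7 and C8 equatorial. C10 and C9 are set by chirality transfer from the C–B stereocentre of 7 with the borylmethyl group equatorial (allylic 1,3-strain against the cis methyl; methyl pseudoaxial, dioxolanyl and aldehyde residue equatorial), reinforced by the intrinsic preference of the α-oxygenated aldehyde for the 8,9-anti diol; C5 follows from the equatorial allyl unit on the forming chair, and C6 should come out α (equatorial, trans to the vinyl group) as expected for an (E)-allylboronate, to be corrected in steps 11–13. The step needs site-selectivity between the two aldehydes, which inductive activation of C9 by O8 should secure, and ring closure faster than a second intermolecular allylation, which the six-membered closure and the bulk of 7 should secure.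

**Step 11**
Reactants: 17 6α,9α-diol lactone
Product: 18 6-ketone with free 9α-hydroxyl
Conditions: TEMPO (cat.), PhI(OAc)2, CH2Cl2, rt
Reagents that add atoms: none
Why: Oxoammonium (TEMPO) oxidation is strongly retarded by steric hindrance, so the equatorial C6 carbinol should be oxidised while the axial, neopentylic C9 carbinol next to the quaternary C10 stays intact.

**Step 12**
Reactants: 18 6-ketone with free 9α-hydroxyl
Product: 19 6-ketone 9α-O-triethylsilyl ether
Conditions: Et3SiOTf, 2,6-lutidine, CH2Cl2, −78 → −20 °C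
Reagents that add atoms: triethylsilyl trifluoromethanesulfonate, CC[Si](CC)(CC)OS(=O)(=O)C(F)(F)F
Why: The silyl triflate with 2,6-lutidine at low temperature should silylate even the hindered C9 hydroxyl faster than it enolises the ketone, protecting O9 for the later acylation.

**Step 13**
Reactants: 19 6-ketone 9α-O-triethylsilyl ether
Product: 20 6β-alcohol 9α-O-triethylsilyl ether
Conditions: LiBH(sBu)3, THF, −78 °C; aq. NH4Cl
Reagents that add atoms: none
Why: The bulky hydride should attack the C6 ketone from the α (equatorial) side because the axial trajectory on the β face is blocked by the syn-axial C14 methyl, giving the axial 6β-alcohol, while the lactone is inert at −78 °C.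

**Step 14**
Reactants: 20 6β-alcohol 9α-O-triethylsilyl ether
Product: 23 C11(13)-methylene lactone with free 6β-hydroxyl, via Mannich base 21 (not isolated), via ammonium iodide 22 (not isolated)
Conditions: LiN(iPr)2 (2.5 equiv; substrate added to the base), THF, −78 °C; Me2N=CH2+ I−, −78 → −20 °C; then MeI, THF/MeOH, rt; then aq. NaHCO3, rt
Reagents that add atoms: N,N-dimethylmethyleneiminium iodide (Eschenmoser's salt), C=[N+](C)C.[I-]
Why: α-Methylenation of the lactone by Mannich reaction of its lithium enolate (the C6 hydroxyl rides as the alkoxide, and fast enolisation at −78 °C forestalls translactonisation), followed by quaternisation and mild-base elimination.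

**Step 15**
Reactants: 23 C11(13)-methylene lactone with free 6β-hydroxyl
Product: 24 6β-O-angelate
Conditions: angelic acid, 2,4,6-Cl3C6H2COCl, Et3N, toluene, rt; then 23, toluene, 80 °C (no DMAP)
Reagents that add atoms: (2Z)-2-methylbut-2-enoic acid (angelic acid), C/C=C(/C)C(=O)O
Why: Yamaguchi esterification through the mixed anhydride without DMAP should acylate the hindered axial 6β-hydroxyl with retention of the angelate (Z) geometry, O9 being blocked as its silyl ether.

**Step 16**
Reactants: 24 6β-O-angelate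
Product: 25 triol with (1R)-1,2-dihydroxyethyl at C10 and free 9α-hydroxyl
Conditions: AcOH/H2O (4:1), 55 °C
Reagents that add atoms: none
Why: Aqueous acetic acid should hydrolyse the terminal acetonide and the triethylsilyl ether while the ester, lactone and conjugated alkenes are inert.

**Step 17**
Reactants: 25 triol
Product: 27 (1R)-oxirane with 5β-vinyl group, via tosylate 26 (not isolated)
Conditions: TsCl, Et3N, Bu2SnO (cat.), CH2Cl2, 0 °C; then DBU, 0 °C → rt
Reagents that add atoms: none
Why: The primary hydroxyl of the 1,2-diol is sulfonylated selectively (stannylene-acetal catalysis) and the adjacent secondary alkoxide displaces the tosylate in a 3-exo-tet closure, so C1 keeps its configuration (R).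

**Step 18**
Reactants: 27 (1R)-oxirane with 5β-vinyl group
Product: 28 C3 aldehyde (5β-CH2CHO)
Conditions: PdCl2(PhCN)2, CuCl2·2H2O, AgNO2 (all cat.), O2 (1 atm), tBuOH/MeNO2 (15:1), rt
Reagents that add atoms: dioxygen, O=O
Why: Aldehyde-selective (anti-Markovnikov) Wacker-type oxidation with a nitrite co-catalyst should act only on the unconjugated monosubstituted alkene, and the hindered allylic position next to the quaternary C10 reinforces terminal oxygenation.

**Step 19**
Reactants: 28 C3 aldehyde
Product: 30 target CNP0113462.3, via Mannich base 29 (not isolated)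
Conditions: Me2N=CH2+ I−, Et3N, CH2Cl2, rt
Reagents that add atoms: N,N-dimethylmethyleneiminium iodide (Eschenmoser's salt), C=[N+](C)C.[I-]
Why: Mannich reaction of the enolisable aldehyde with the iminium salt and loss of dimethylamine should install the C15 methylene under mild amine conditions that leave the epoxide, the esters and the free C9 hydroxyl alone.

**Compound list**
1 | methyl (4S)-2,2-dimethyl-1,3-dioxolane-4-carboxylate | COC(=O)[C@@H]1COC(C)(C)O1 | starting material
2 | (4S)-N-methoxy-N,2,2-trimethyl-1,3-dioxolane-4-carboxamide | CON(C)C(=O)[C@@H]1COC(C)(C)O1 | intermediate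
3 | 1-[(4S)-2,2-dimethyl-1,3-dioxolan-4-yl]ethan-1-one | CC(=O)[C@@H]1COC(C)(C)O1 | intermediate
4 | (2E)-3-[(4R)-2,2-dimethyl-1,3-dioxolan-4-yl]-N-methoxy-N-methylbut-2-enamide | CON(C)C(=O)/C=C(\C)[C@@H]1COC(C)(C)O1 | intermediate
5 | (2E)-3-[(4R)-2,2-dimethyl-1,3-dioxolan-4-yl]but-2-enal | O=C/C=C(\C)[C@@H]1COC(C)(C)O1 | intermediate
6 | (4R)-2,2-dimethyl-4-[(2E)-penta-2,4-dien-2-yl]-1,3-dioxolane | C=C/C=C(\C)[C@@H]1COC(C)(C)O1 | intermediate
7 | 2,2'-{(2R,3E)-4-[(4R)-2,2-dimethyl-1,3-dioxolan-4-yl]pent-3-ene-1,2-diyl}bis(4,4,5,5-tetramethyl-1,3,2-dioxaborolane) | CC1(C)OB(OC1(C)C)C[C@@H](B2OC(C)(C)C(C)(C)O2)/C=C(\C)[C@@H]3COC(C)(C)O3 | intermediate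
8 | (4S)-2,2-dimethyl-1,3-dioxolane-4-carbaldehyde | O=C[C@@H]1COC(C)(C)O1 | intermediate
9 | methyl (2Z)-3-[(4R)-2,2-dimethyl-1,3-dioxolan-4-yl]prop-2-enoate | COC(=O)/C=C\[C@@H]1COC(C)(C)O1 | intermediate
10 | methyl (3S)-3-[(4R)-2,2-dimethyl-1,3-dioxolan-4-yl]pent-4-enoate | COC(=O)C[C@@H](C=C)[C@@H]1COC(C)(C)O1 | intermediate
11 | (4S,5R)-4-ethenyl-5-(hydroxymethyl)oxolan-2-one | C1C(=O)O[C@@H](CO)[C@@H]1C=C | intermediate
12 | (2R,3S)-3-ethenyl-5-oxooxolane-2-carbaldehyde | C1C(=O)O[C@@H](C=O)[C@@H]1C=C | intermediate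
13 | (2R,3R)-5-oxo-3-(1,2,4-trioxolan-3-yl)oxolane-2-carbaldehyde (both epimers at the trioxolane carbon) | C1C(=O)O[C@@H](C=O)[C@@H]1C2OCOO2 | intermediate
14 | (2R,3R)-5-oxooxolane-2,3-dicarbaldehyde | C1C(=O)O[C@@H](C=O)[C@@H]1C=O | intermediate
15 | mono-adduct: C9–C10 bond formed; C9 O-pinacolboryl; (E)-C4=C5 alkene bearing C15H2–Bpin; C6 aldehyde free | C1C(=O)O[C@H]([C@@H]1C=O)[C@@H](OB2OC(C)(C)C(C)(C)O2)[C@](C)(/C=C/CB3OC(C)(C)C(C)(C)O3)[C@@H]4COC(C)(C)O4 | intermediate
16 | 6α,9α-bis(O-pinacolboryl) ester of 17 | C1C(=O)O[C@@H]2[C@@H]1[C@H](OB3OC(C)(C)C(C)(C)O3)[C@@H](C=C)[C@](C)([C@@H]4COC(C)(C)O4)[C@@H]2OB5OC(C)(C)C(C)(C)O5 | intermediate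
17 | (3aS,4R,5S,6S,7S,7aR)-6-[(4R)-2,2-dimethyl-1,3-dioxolan-4-yl]-5-ethenyl-4,7-dihydroxy-6-methylhexahydro-1-benzofuran-2(3H)-one (trans-fused 8α,12-lactone; 6α-OH; 9α-OH; 5β-vinyl; 10β-methyl) | C1C(=O)O[C@@H]2[C@@H]1[C@H](O)[C@@H](C=C)[C@](C)([C@@H]3COC(C)(C)O3)[C@@H]2O | intermediate
18 | 6-oxo analogue of 17 (9α-OH free) | C1C(=O)O[C@@H]2[C@@H]1C(=O)[C@@H](C=C)[C@](C)([C@@H]3COC(C)(C)O3)[C@@H]2O | intermediate
19 | 9α-O-triethylsilyl ether of 18 | C1C(=O)O[C@@H]2[C@@H]1C(=O)[C@@H](C=C)[C@](C)([C@@H]3COC(C)(C)O3)[C@@H]2O[Si](CC)(CC)CC | intermediate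
20 | 6β-alcohol (axial) 9α-O-triethylsilyl ether | C1C(=O)O[C@@H]2[C@@H]1[C@@H](O)[C@@H](C=C)[C@](C)([C@@H]3COC(C)(C)O3)[C@@H]2O[Si](CC)(CC)CC | intermediate
21 | 11-(dimethylaminomethyl) derivative of 20 (C11 epimers) | CN(C)CC1C(=O)O[C@@H]2[C@@H]1[C@@H](O)[C@@H](C=C)[C@](C)([C@@H]3COC(C)(C)O3)[C@@H]2O[Si](CC)(CC)CC | intermediate
22 | 11-(trimethylammoniomethyl) iodide of 20 (C11 epimers) | C[N+](C)(C)CC1C(=O)O[C@@H]2[C@@H]1[C@@H](O)[C@@H](C=C)[C@](C)([C@@H]3COC(C)(C)O3)[C@@H]2O[Si](CC)(CC)CC.[I-] | intermediate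
23 | 11(13)-methylene lactone; 6β-OH; 9α-OSiEt3; 5β-vinyl; dioxolane | C=C1C(=O)O[C@@H]2[C@@H]1[C@@H](O)[C@@H](C=C)[C@](C)([C@@H]3COC(C)(C)O3)[C@@H]2O[Si](CC)(CC)CC | intermediate
24 | 6β-O-[(2Z)-2-methylbut-2-enoyl] ester of 23 | C=C1C(=O)O[C@@H]2[C@@H]1[C@@H](OC(=O)/C(C)=C\C)[C@@H](C=C)[C@](C)([C@@H]3COC(C)(C)O3)[C@@H]2O[Si](CC)(CC)CC | intermediate
25 | triol: 6β-angelate; 9α-OH; 10α-[(1R)-1,2-dihydroxyethyl] | C=C1C(=O)O[C@@H]2[C@@H]1[C@@H](OC(=O)/C(C)=C\C)[C@@H](C=C)[C@](C)([C@@H](O)CO)[C@@H]2O | intermediate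
26 | primary (C2) 4-methylbenzenesulfonate of 25 | C=C1C(=O)O[C@@H]2[C@@H]1[C@@H](OC(=O)/C(C)=C\C)[C@@H](C=C)[C@](C)([C@@H](O)COS(=O)(=O)c3ccc(C)cc3)[C@@H]2O | intermediate
27 | 10α-[(2R)-oxiran-2-yl] compound with 5β-vinyl; 6β-angelate; 9α-OH | C=C1C(=O)O[C@@H]2[C@@H]1[C@@H](OC(=O)/C(C)=C\C)[C@@H](C=C)[C@](C)([C@@H]3CO3)[C@@H]2O | intermediate
28 | 5β-(2-oxoethyl) aldehyde | C=C1C(=O)O[C@@H]2[C@@H]1[C@@H](OC(=O)/C(C)=C\C)[C@@H](CC=O)[C@](C)([C@@H]3CO3)[C@@H]2O | intermediate
29 | 5β-[1-(dimethylamino)-3-oxopropan-2-yl] Mannich base (C4 epimers) | C=C1C(=O)O[C@@H]2[C@@H]1[C@@H](OC(=O)/C(C)=C\C)[C@@H](C(CN(C)C)C=O)[C@](C)([C@@H]3CO3)[C@@H]2O | intermediate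
30 | (3aS,4S,5R,6S,7S,7aR)-7-hydroxy-6-methyl-3-methylidene-6-[(2R)-oxiran-2-yl]-2-oxo-5-(3-oxoprop-1-en-2-yl)octahydro-1-benzofuran-4-yl (2Z)-2-methylbut-2-enoate | C=C1C(=O)O[C@@H]2[C@@H]1[C@@H](OC(=O)/C(C)=C\C)[C@@H](C(=C)C=O)[C@](C)([C@@H]1CO1)[C@@H]2O | target

**Totals**
Total step count: 19.
Longest linear sequence: 15 steps (steps 1–5, then 10–19). Fragment B takes 4 steps (6–9).

**Steps most likely to fail**

Step 10. The first allylboration may fail to discriminate between the two aldehydes, or the dialdehyde may be lost by hydration or β-elimination before it is consumed. A stepwise fallback makes the same two bonds in two operations. It sets out from 11. Ozonolysis of 11 in CH2Cl2/MeOH containing TsOH, with Me2S work-up, should give the hydroxy acetal (4R,5R)-4-(dimethoxymethyl)-5-(hydroxymethyl)oxolan-2-one F1. Dess–Martin oxidation should give (2R,3R)-3-(dimethoxymethyl)-5-oxooxolane-2-carbaldehyde F2, in which only the α-oxygenated aldehyde is free. Allylboration with 7 (toluene, 60 °C) should then give the C9 O-boryl (E)-allylboronate acetal F3. Acetal exchange (pyridinium 4-methylbenzenesulfonate, acetone with 2 equiv H2O, 40 °C, in which the dioxolane is stable) releases the C6 aldehyde, that is 15. This closes to 16 and is hydrolysed to 17, where the route is rejoined.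

Step 18. Markovnikov oxidation to the methyl ketone may compete, or chloride may open the oxirane under the palladium/copper conditions. The fallback sets out from 27. Hydroboration with 9-borabicyclo[3.3.1]nonane (THF, rt), which should prefer the unconjugated vinyl group over the electron-poor conjugated alkenes, gives the B-alkyl borane F6. Oxidation with NaBO3·4H2O gives the primary alcohol F7, and Dess–Martin oxidation returns to the route at 28.

Step 11. The oxidant may discriminate poorly between the two secondary carbinols, leading to over-oxidation at C9. The fallback sets out from 17. Exhaustive silylation (excess Et3SiOTf, 2,6-lutidine) gives the 6α,9α-bis(triethylsilyl) ether F4. Selective hydrolysis of the unhindered equatorial C6 silyl ether (AcOH/THF/H2O, 0 °C) gives the 9α-O-triethylsilyl 6α-alcohol F5. Dess–Martin oxidation then gives 19 directly, where the route is rejoined.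

**Further compounds**
F1 | step 10 | (4R,5R)-4-(dimethoxymethyl)-5-(hydroxymethyl)oxolan-2-one | C1C(=O)O[C@@H](CO)[C@@H]1C(OC)OC
F2 | step 10 | (2R,3R)-3-(dimethoxymethyl)-5-oxooxolane-2-carbaldehyde | C1C(=O)O[C@@H](C=O)[C@@H]1C(OC)OC
F3 | step 10 | C9 O-pinacolboryl (E)-allylboronate with C6 as dimethyl acetal | C1C(=O)O[C@H]([C@@H]1C(OC)OC)[C@@H](OB2OC(C)(C)C(C)(C)O2)[C@](C)(/C=C/CB3OC(C)(C)C(C)(C)O3)[C@@H]4COC(C)(C)O4
F4 | step 11 | 6α,9α-bis(O-triethylsilyl) ether of 17 | C1C(=O)O[C@@H]2[C@@H]1[C@H](O[Si](CC)(CC)CC)[C@@H](C=C)[C@](C)([C@@H]3COC(C)(C)O3)[C@@H]2O[Si](CC)(CC)CC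
F5 | step 11 | 9α-O-triethylsilyl ether of 17 with free 6α-hydroxyl | C1C(=O)O[C@@H]2[C@@H]1[C@H](O)[C@@H](C=C)[C@](C)([C@@H]3COC(C)(C)O3)[C@@H]2O[Si](CC)(CC)CC
F6 | step 18 | B-alkyl-9-borabicyclo[3.3.1]nonane adduct of 27 (boron on C3) | C=C1C(=O)O[C@@H]2[C@@H]1[C@@H](OC(=O)/C(C)=C\C)[C@@H](CCB3C4CCCC3CCC4)[C@](C)([C@@H]5CO5)[C@@H]2O
F7 | step 18 | 5β-(2-hydroxyethyl) primary alcohol | C=C1C(=O)O[C@@H]2[C@@H]1[C@@H](OC(=O)/C(C)=C\C)[C@@H](CCO)[C@](C)([C@@H]3CO3)[C@@H]2O
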